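**Plan**

- Positions follow octahydro-1H-indene numbering: C1 acetyl, C2 angeloyloxy, C3, C3a, C4 methylidene, C5, C6 acetoxy, C7 isopropyl, C7a.
- Retrosynthesis: the C2 angelate and the C1 acetyl group (from a thioester) are cut first, then the C4 methylidene/C5 methylene pair is traced back to an allylsilane (C4(CH2SiMe3)=C5). The cyclohexene is then cut at C6–C7 and C3a–C7a (retro-Diels–Alder).
- Enabling feature: ring carbons C3a–C4–C5–C6, with the one-carbon branch on C4 and oxygen on C6, are a 1-acetoxy-3-(silylmethyl)butadiene. C7–C7a is an (E)-alkene bearing the isopropyl group, and the cyclopentane carbons C1–C3 are the three-atom tether of a 1,3,8-nonatriene.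
- Forward: the acyclic chain is built linearly (aldol for C1–C2, Wittig for C3a=C4, boryl olefination for C5=C6). One thermal intramolecular Diels–Alder reaction then closes both rings together, silicon is removed to unveil the methylidene group, and the two acyl groups are adjusted.
- Stereochemistry: C1 and C2 come from an Evans syn-aldol with (R)-4-benzyloxazolidinone. C3a, C6, C7 and C7a come from the cycloaddition (alkene geometries, tether-exo mode, π-face set by C1). The angelate geometry comes from angelic acid.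

Key step: step 13

Assumption: 3-[(4-methoxybenzyl)oxy]propanal (8) is taken as purchasable; otherwise it is two routine steps from propane-1,3-diol.

**Route**

Step 1
Reactants: 1 3-methylbutanal; 2 malonic acid
Product: 4 (3E)-5-methylhex-3-enoic acid, via alkylidenemalonic acid 3 (not isolated)
Conditions: piperidinium acetate (cat.), DMSO, 100 °C
Reagents that add atoms: none
Why: Knoevenagel–Doebner condensation under deconjugating conditions, in which the alkylidenemalonic acid equilibrates to its β,γ-unsaturated isomer and this decarboxylates to the (E)-alk-3-enoic acid.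

Step 2
Reactants: 4 (3E)-5-methylhex-3-enoic acid; 5 (4R)-4-benzyl-1,3-oxazolidin-2-one
Product: 7 (4R)-4-benzyl-3-[(3E)-5-methylhex-3-enoyl]-1,3-oxazolidin-2-one, via mixed pivalic anhydride 6 (not isolated)
Conditions: PivCl, Et3N, THF, −20 °C; then 5, LiCl, −20 °C → rt
Reagents that add atoms: none
Why: N-acylation of the oxazolidinone through the mixed pivalic anhydride, a mild method that should not move the β,γ-double bond into conjugation.

Step 3
Reactants: 7 (4R)-4-benzyl-3-[(3E)-5-methylhex-3-enoyl]-1,3-oxazolidin-2-one; 8 3-[(4-methoxybenzyl)oxy]propanal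
Product: 10 (4R)-4-benzyl-3-{(2R,3S)-3-hydroxy-5-[(4-methoxybenzyl)oxy]-2-[(1E)-3-methylbut-1-en-1-yl]pentanoyl}-1,3-oxazolidin-2-one, via boron dienolate 9 (not isolated)
Conditions: Bu2BOTf, i-Pr2NEt, CH2Cl2, −78 → 0 °C; 8, −78 → 0 °C; then pH 7 buffer, MeOH, H2O2, 0 °C
Reagents that add atoms: none
Why: Evans syn-aldol reaction, in which the (Z)-boron dienolate reacts at its α-carbon through a closed chair transition state on the face away from the benzyl group, which should set the (2R,3S) pair that becomes C1 and C2 of the ring system.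

Step 4
Reactants: 10 the aldol adduct
Product: 11 (4R)-4-benzyl-3-{(2R,3S)-5-[(4-methoxybenzyl)oxy]-2-[(1E)-3-methylbut-1-en-1-yl]-3-[(triethylsilyl)oxy]pentanoyl}-1,3-oxazolidin-2-one
Conditions: TESOTf, 2,6-lutidine, CH2Cl2, −78 °C
Reagents that add atoms: triethylsilyl trifluoromethanesulfonate, CC[Si](CC)(CC)OS(=O)(=O)C(F)(F)F
Why: Silylation of the secondary alcohol with a silyl triflate and a hindered pyridine base, fast at low temperature and free of retro-aldol cleavage.

Step 5
Reactants: 11 the silylated imide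
Product: 12 S-ethyl (2R,3S)-5-[(4-methoxybenzyl)oxy]-2-[(1E)-3-methylbut-1-en-1-yl]-3-[(triethylsilyl)oxy]pentanethioate
Conditions: EtSH, n-BuLi, THF, 0 °C; then 11, 0 °C
Reagents that add atoms: ethanethiol, CCS
Why: Transthioesterification of the N-acyloxazolidinone with lithium ethanethiolate, which attacks the exocyclic carbonyl group and should release the auxiliary without epimerisation at the α-carbon.

Step 6
Reactants: 12 the thioester
Product: 13 S-ethyl (2R,3S)-5-hydroxy-2-[(1E)-3-methylbut-1-en-1-yl]-3-[(triethylsilyl)oxy]pentanethioate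
Conditions: DDQ, CH2Cl2–pH 7 buffer, 0 °C
Reagents that add atoms: none
Why: Oxidative cleavage of the 4-methoxybenzyl ether by DDQ through the benzylic oxocarbenium ion, orthogonal to the silyl ether, the thioester and the alkene.

Step 7
Reactants: 13 the primary alcohol
Product: 14 S-ethyl (2R,3S)-2-[(1E)-3-methylbut-1-en-1-yl]-5-oxo-3-[(triethylsilyl)oxy]pentanethioate
Conditions: Dess–Martin periodinane, pyridine, CH2Cl2, 0 °C → rt
Reagents that add atoms: none
Why: Dess–Martin oxidation of the primary alcohol to the aldehyde under buffered conditions that should neither epimerise the thioester α-carbon nor eliminate the β-silyloxy group.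

Step 8
Reactants: 15 methyltriphenylphosphonium bromide
Product: 17 triphenyl[2-(trimethylsilyl)ethyl]phosphonium iodide, via methylidenetriphenylphosphorane 16 (not isolated)
Conditions: n-BuLi, THF, 0 °C; Me3SiCH2I, 0 °C → rt
Reagents that add atoms: (iodomethyl)trimethylsilane, C[Si](C)(C)CI
Why: C-alkylation of the non-stabilised ylide with the primary iodide, which stops at the phosphonium salt when one equivalent of base is used.

Step 9
Reactants: 17 triphenyl[2-(trimethylsilyl)ethyl]phosphonium iodide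
Product: 19 2-(triphenylphosphoranylidene)-3-(trimethylsilyl)propanal, via silylethylidene ylide 18 (not isolated)
Conditions: NaHMDS, THF, 0 °C; HCO2Et, 0 °C → rt
Reagents that add atoms: ethyl formate, CCOC=O
Why: Formylation of a non-stabilised ylide with a formate ester (ylide acylation), after which the released ethoxide deprotonates the formylphosphonium ion to the stabilised ylide.

Step 10
Reactants: 14 the aldehyde; 19 2-(triphenylphosphoranylidene)-3-(trimethylsilyl)propanal
Product: 20 S-ethyl (2R,3S,5Z)-6-formyl-2-[(1E)-3-methylbut-1-en-1-yl]-3-[(triethylsilyl)oxy]-7-(trimethylsilyl)hept-5-enethioate (chain trans to CHO, cis to CH2SiMe3)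
Conditions: 19, toluene, 90 °C
Reagents that add atoms: none
Why: Wittig olefination with an α-substituted formyl-stabilised ylide, which should give the trisubstituted enal with the chain trans to the formyl group and reacts with the aldehyde but not with the thioester.

Step 11
Reactants: 20 the enal
Product: 21 S-ethyl (2R,3S,5Z,7E)-2-[(1E)-3-methylbut-1-en-1-yl]-8-(4,4,5,5-tetramethyl-1,3,2-dioxaborolan-2-yl)-3-[(triethylsilyl)oxy]-6-[(trimethylsilyl)methyl]octa-5,7-dienethioate
Conditions: Cl2CHB(pin), CrCl2, LiI, THF, rt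
Reagents that add atoms: 2-(dichloromethyl)-4,4,5,5-tetramethyl-1,3,2-dioxaborolane, ClC(Cl)B1OC(C)(C)C(C)(C)O1
Why: Takai–Utimoto-type boryl olefination, in which the geminal dichromium species adds to the aldehyde and the β-oxido intermediate eliminates to the (E)-alkenylboronate, selectively at the aldehyde.

Step 12
Reactants: 21 the dienylboronate
Product: 22 S-ethyl (2R,3S,5Z,7E)-8-(acetyloxy)-2-[(1E)-3-methylbut-1-en-1-yl]-3-[(triethylsilyl)oxy]-6-[(trimethylsilyl)methyl]octa-5,7-dienethioate
Conditions: Cu(OAc)2, Et3N, 4 Å MS, MeCN, rt, argon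
Reagents that add atoms: copper diacetate, CC(=O)[O-].CC(=O)[O-].[Cu+2]
Why: Chan–Lam-type C–O coupling, in which the alkenyl group passes from boron to divalent copper acetate and leaves with an acetate ligand by reductive elimination, which should keep the (E)-geometry under conditions that spare the thioester, the silyl ether and the allylsilane.

Step 13
Reactants: 22 the (5Z,7E)-dienyl acetate with the tethered (E)-alkene
Product: 23 S-ethyl (1R,2S,3aR,6S,7S,7aR)-6-(acetyloxy)-7-(propan-2-yl)-2-[(triethylsilyl)oxy]-4-[(trimethylsilyl)methyl]-2,3,3a,6,7,7a-hexahydro-1H-indene-1-carbothioate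
Conditions: toluene (0.01 M), BHT (cat.), sealed tube, 170 °C
Reagents that add atoms: none
Why: A thermal, concerted suprafacial [4+2] cycloaddition of the 1-acetoxy-3-(silylmethyl)diene with the tethered (E)-alkene, that is an intramolecular Diels–Alder reaction of a 1,3,8-nonatriene, should form C3a–C7a and C6–C7 in one operation. The cyclopentane closes by bonding of the tether-bearing diene terminus to the tether-bearing alkene carbon (exo with respect to both π-systems, a 5-exo closure), and the fused cyclohexene closes by the cycloaddition itself with the new C4=C5 bond carrying the silylmethyl group. The (E)-alkene places the isopropyl group and H-7a cis, the (E,E)-diene places the acetoxy group and C3 cis, and the tether-exo (isopropyl-endo) transition state makes the ring fusion trans and the acetoxy and isopropyl groups cis. That mode is expected to win over the tether-endo one because there the branched carbon C1 would lie under the diene carbon that carries the CH2SiMe3 group, so this group is both the latent methylidene and a steric directing group. The π-face is set by the C1 stereocentre, whose thioester should take the pseudo-equatorial site anti to C7 with H-1 eclipsing the alkene, leaving the smaller silyloxy group at C2 pseudo-axial. The step therefore needs tether-exo and facial selectivity, and both rest on these two substrate elements and on the geometric purity of 22.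

Step 14
Reactants: 23 the cycloadduct
Product: 24 S-ethyl (1R,2S,3aR,6R,7S,7aR)-6-(acetyloxy)-2-hydroxy-4-methylidene-7-(propan-2-yl)octahydro-1H-indene-1-carbothioate
Conditions: TFA, CH2Cl2, 0 °C; then THF–H2O, 0 °C
Reagents that add atoms: none
Why: Protodesilylation of the allylsilane (SE2' protonation at C5, loss of silicon from the β-silyl cation) should give the exocyclic alkene under kinetic control, and the same acid hydrolyses the triethylsilyl ether, while the allylic acetate and the thioester react far more slowly.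

Step 15
Reactants: 24 the hydroxy thioester; 25 angelic acid, (2Z)-2-methylbut-2-enoic acid
Product: 27 S-ethyl (1R,2S,3aR,6R,7S,7aR)-6-(acetyloxy)-4-methylidene-2-{[(2Z)-2-methylbut-2-enoyl]oxy}-7-(propan-2-yl)octahydro-1H-indene-1-carbothioate, via mixed trichlorobenzoic anhydride 26 (not isolated)
Conditions: 25, 2,4,6-trichlorobenzoyl chloride, Et3N, toluene, rt; then 24, 75 °C
Reagents that add atoms: none
Why: Yamaguchi-type mixed-anhydride esterification without a nucleophilic catalyst, conditions under which the angeloyl group should be transferred without isomerisation to the tigloyl group and the carbinol configuration is untouched.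

Step 16
Reactants: 27 the angelate thioester
Product: 28 (1R,2S,3aR,6R,7S,7aR)-1-acetyl-6-(acetyloxy)-4-methylidene-7-(propan-2-yl)octahydro-1H-inden-2-yl (2Z)-2-methylbut-2-enoate
Conditions: MeZnCl, PdCl2(PPh3)2 (10 mol %), THF–toluene, rt
Reagents that add atoms: methylzinc chloride, C[Zn]Cl
Why: Fukuyama coupling, in which zerovalent palladium inserts into the C–S bond and transmetalation with the methylzinc reagent and reductive elimination give the methyl ketone under neutral conditions that should spare both esters, both alkenes and the base-sensitive β-acyloxy ketone.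

**Compound list**

1 | 3-methylbutanal | CC(C)CC=O | starting material
2 | malonic acid | OC(=O)CC(=O)O | starting material
3 | 2-(3-methylbutylidene)propanedioic acid | CC(C)CC=C(C(=O)O)C(=O)O | intermediate
4 | (3E)-5-methylhex-3-enoic acid | CC(C)/C=C/CC(=O)O | intermediate
5 | (4R)-4-benzyl-1,3-oxazolidin-2-one | O=C1N[C@H](Cc2ccccc2)CO1 | starting material
6 | (3E)-5-methylhex-3-enoic pivalic anhydride | CC(C)/C=C/CC(=O)OC(=O)C(C)(C)C | intermediate
7 | (4R)-4-benzyl-3-[(3E)-5-methylhex-3-enoyl]-1,3-oxazolidin-2-one | CC(C)/C=C/CC(=O)N1[C@H](Cc2ccccc2)COC1=O | intermediate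
8 | 3-[(4-methoxybenzyl)oxy]propanal | O=CCCOCc1ccc(OC)cc1 | starting material
9 | (4R)-4-benzyl-3-{(1Z,3E)-1-[(dibutylboranyl)oxy]-5-methylhexa-1,3-dien-1-yl}-1,3-oxazolidin-2-one | CC(C)/C=C/C=C(\OB(CCCC)CCCC)N1[C@H](Cc2ccccc2)COC1=O | intermediate
10 | (4R)-4-benzyl-3-{(2R,3S)-3-hydroxy-5-[(4-methoxybenzyl)oxy]-2-[(1E)-3-methylbut-1-en-1-yl]pentanoyl}-1,3-oxazolidin-2-one | CC(C)/C=C/[C@@H](C(=O)N1[C@H](Cc2ccccc2)COC1=O)[C@@H](O)CCOCc1ccc(OC)cc1 | intermediate
11 | (4R)-4-benzyl-3-{(2R,3S)-5-[(4-methoxybenzyl)oxy]-2-[(1E)-3-methylbut-1-en-1-yl]-3-[(triethylsilyl)oxy]pentanoyl}-1,3-oxazolidin-2-one | CC(C)/C=C/[C@@H](C(=O)N1[C@H](Cc2ccccc2)COC1=O)[C@@H](O[Si](CC)(CC)CC)CCOCc1ccc(OC)cc1 | intermediate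
12 | S-ethyl (2R,3S)-5-[(4-methoxybenzyl)oxy]-2-[(1E)-3-methylbut-1-en-1-yl]-3-[(triethylsilyl)oxy]pentanethioate | CC(C)/C=C/[C@@H](C(=O)SCC)[C@@H](O[Si](CC)(CC)CC)CCOCc1ccc(OC)cc1 | intermediate
13 | S-ethyl (2R,3S)-5-hydroxy-2-[(1E)-3-methylbut-1-en-1-yl]-3-[(triethylsilyl)oxy]pentanethioate | CC(C)/C=C/[C@@H](C(=O)SCC)[C@@H](O[Si](CC)(CC)CC)CCO | intermediate
14 | S-ethyl (2R,3S)-2-[(1E)-3-methylbut-1-en-1-yl]-5-oxo-3-[(triethylsilyl)oxy]pentanethioate | CC(C)/C=C/[C@@H](C(=O)SCC)[C@@H](O[Si](CC)(CC)CC)CC=O | intermediate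
15 | methyltriphenylphosphonium bromide | C[P+](c1ccccc1)(c1ccccc1)c1ccccc1.[Br-] | starting material
16 | methylidenetriphenylphosphorane | C=P(c1ccccc1)(c1ccccc1)c1ccccc1 | intermediate
17 | triphenyl[2-(trimethylsilyl)ethyl]phosphonium iodide | C[Si](C)(C)CC[P+](c1ccccc1)(c1ccccc1)c1ccccc1.[I-] | intermediate
18 | triphenyl[2-(trimethylsilyl)ethylidene]phosphorane | C[Si](C)(C)CC=P(c1ccccc1)(c1ccccc1)c1ccccc1 | intermediate
19 | 2-(triphenylphosphoranylidene)-3-(trimethylsilyl)propanal | C[Si](C)(C)CC(C=O)=P(c1ccccc1)(c1ccccc1)c1ccccc1 | intermediate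
20 | S-ethyl (2R,3S,5Z)-6-formyl-2-[(1E)-3-methylbut-1-en-1-yl]-3-[(triethylsilyl)oxy]-7-(trimethylsilyl)hept-5-enethioate | CC(C)/C=C/[C@@H](C(=O)SCC)[C@@H](O[Si](CC)(CC)CC)C/C=C(\C[Si](C)(C)C)C=O | intermediate
21 | S-ethyl (2R,3S,5Z,7E)-2-[(1E)-3-methylbut-1-en-1-yl]-8-(4,4,5,5-tetramethyl-1,3,2-dioxaborolan-2-yl)-3-[(triethylsilyl)oxy]-6-[(trimethylsilyl)methyl]octa-5,7-dienethioate | CC(C)/C=C/[C@@H](C(=O)SCC)[C@@H](O[Si](CC)(CC)CC)C/C=C(\C[Si](C)(C)C)/C=C/B1OC(C)(C)C(C)(C)O1 | intermediate
22 | S-ethyl (2R,3S,5Z,7E)-8-(acetyloxy)-2-[(1E)-3-methylbut-1-en-1-yl]-3-[(triethylsilyl)oxy]-6-[(trimethylsilyl)methyl]octa-5,7-dienethioate | CC(C)/C=C/[C@@H](C(=O)SCC)[C@@H](O[Si](CC)(CC)CC)C/C=C(\C[Si](C)(C)C)/C=C/OC(C)=O | intermediate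
23 | S-ethyl (1R,2S,3aR,6S,7S,7aR)-6-(acetyloxy)-7-(propan-2-yl)-2-[(triethylsilyl)oxy]-4-[(trimethylsilyl)methyl]-2,3,3a,6,7,7a-hexahydro-1H-indene-1-carbothioate | C[Si](C)(C)CC1=C[C@@H](OC(C)=O)[C@@H](C(C)C)[C@@H]2[C@@H](C(=O)SCC)[C@@H](O[Si](CC)(CC)CC)C[C@@H]12 | intermediate
24 | S-ethyl (1R,2S,3aR,6R,7S,7aR)-6-(acetyloxy)-2-hydroxy-4-methylidene-7-(propan-2-yl)octahydro-1H-indene-1-carbothioate | C=C1C[C@@H](OC(C)=O)[C@@H](C(C)C)[C@@H]2[C@@H](C(=O)SCC)[C@@H](O)C[C@@H]12 | intermediate
25 | angelic acid, (2Z)-2-methylbut-2-enoic acid | C/C=C(/C)C(=O)O | starting material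
26 | (2Z)-2-methylbut-2-enoic 2,4,6-trichlorobenzoic anhydride | C/C=C(/C)C(=O)OC(=O)c1c(Cl)cc(Cl)cc1Cl | intermediate
27 | S-ethyl (1R,2S,3aR,6R,7S,7aR)-6-(acetyloxy)-4-methylidene-2-{[(2Z)-2-methylbut-2-enoyl]oxy}-7-(propan-2-yl)octahydro-1H-indene-1-carbothioate | C=C1C[C@@H](OC(C)=O)[C@@H](C(C)C)[C@@H]2[C@@H](C(=O)SCC)[C@@H](OC(=O)/C(C)=C\C)C[C@@H]12 | intermediate
28 | (1R,2S,3aR,6R,7S,7aR)-1-acetyl-6-(acetyloxy)-4-methylidene-7-(propan-2-yl)octahydro-1H-inden-2-yl (2Z)-2-methylbut-2-enoate | C=C1C[C@@H](OC(C)=O)[C@@H](C(C)C)[C@@H]2[C@@H](C(C)=O)[C@@H](OC(=O)/C(C)=C\C)C[C@@H]12 | target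

**Step count and risks**

Total step count: 16. Longest linear sequence: 14 steps (steps 1–7 and 10–16); steps 8 and 9 make the Wittig reagent.

Step 13 (key step). What may go wrong: at the temperature that an unactivated alkene needs, the tether-endo transition state may compete and give the cis ring fusion, and the π-facial preference may erode. Fallback (carbonyl-activated dienophile, so that the endo rule enforces the trans fusion), setting out from 12 and coming back at 23:
- Cross-metathesis of the internal alkene of 12 with methyl vinyl ketone (second-generation Hoveyda–Grubbs catalyst, CH2Cl2, 40 °C) would give the enone S-ethyl (2R,3S)-5-[(4-methoxybenzyl)oxy]-2-[(1E)-3-oxobut-1-en-1-yl]-3-[(triethylsilyl)oxy]pentanethioate F1.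
- DDQ would free the 5-hydroxy analogue F2, and Dess–Martin oxidation would give the 5-oxo analogue F3.
- Wittig reaction with 19 would give the 2-[(1E)-3-oxobut-1-en-1-yl] analogue of 20 F4, and boryl olefination the corresponding analogue of 21 F5.
- Copper-mediated acetoxylation, run without amine because H-2 is now vinylogously acidic, would give the corresponding analogue of 22 F6.
- Me2AlCl (CH2Cl2, −78 → −20 °C) would promote the intramolecular Diels–Alder reaction through the acetyl-endo, tether-exo transition state to the 7-acetyl analogue of 23 F7.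
- Non-basic methylenation (Zn, CH2Br2, TiCl4) would give the 7-(prop-1-en-2-yl) analogue of 23 F8.
- Hydrogenation with RhCl(PPh3)3 (H2, benzene), which should leave the trisubstituted ring alkene alone, comes back to the route at 23.

Step 12. What may go wrong: protodeboronation or oxidative homocoupling of the dienylboronate, or erosion of the (7E) geometry during transfer to copper. Fallback (oxygen introduced after the cycloaddition), setting out from 21 and coming back at 23: the dienylboronate itself would be heated (toluene, 170 °C) to give, by the same cycloaddition, the 6-(4,4,5,5-tetramethyl-1,3,2-dioxaborolan-2-yl) analogue of 23 F9 (boron in place of the acetoxy group, same orientation). Oxidation of the allylic boronate (H2O2, pH 7 buffer, THF, 0 °C), which proceeds with retention at carbon, would give the 6-hydroxy analogue of 23 F10. Acetylation (Ac2O, DMAP, pyridine) comes back to the route at 23.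

Step 15. What may go wrong: slow acylation of the hindered secondary alcohol, during which triethylamine may trigger β-elimination of the β-acyloxy thioester or the angeloyl group may isomerise to the tigloyl group. Fallback (the angelate double bond built on the molecule), setting out from 24 and coming back at 27: esterification with 2-[bis(2,2,2-trifluoroethoxy)phosphoryl]propanoic acid (DCC, DMAP cat., CH2Cl2, 0 °C) would give S-ethyl (1R,2S,3aR,6R,7S,7aR)-6-(acetyloxy)-2-({2-[bis(2,2,2-trifluoroethoxy)phosphoryl]propanoyl}oxy)-4-methylidene-7-(propan-2-yl)octahydro-1H-indene-1-carbothioate F11 (mixture at the phosphonate carbon). A Still–Gennari olefination (KHMDS, 18-crown-6, THF, −78 °C; acetaldehyde), in which the phosphonate is deprotonated in preference to the thioester, would then form the (Z)-2-methylbut-2-enoate and come back to the route at 27.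

**Further compounds**

F1 | step 13 | S-ethyl (2R,3S)-5-[(4-methoxybenzyl)oxy]-2-[(1E)-3-oxobut-1-en-1-yl]-3-[(triethylsilyl)oxy]pentanethioate | CC(=O)/C=C/[C@@H](C(=O)SCC)[C@@H](O[Si](CC)(CC)CC)CCOCc1ccc(OC)cc1
F2 | step 13 | S-ethyl (2R,3S)-5-hydroxy-2-[(1E)-3-oxobut-1-en-1-yl]-3-[(triethylsilyl)oxy]pentanethioate | CC(=O)/C=C/[C@@H](C(=O)SCC)[C@@H](O[Si](CC)(CC)CC)CCO
F3 | step 13 | S-ethyl (2R,3S)-5-oxo-2-[(1E)-3-oxobut-1-en-1-yl]-3-[(triethylsilyl)oxy]pentanethioate | CC(=O)/C=C/[C@@H](C(=O)SCC)[C@@H](O[Si](CC)(CC)CC)CC=O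
F4 | step 13 | S-ethyl (2R,3S,5Z)-6-formyl-2-[(1E)-3-oxobut-1-en-1-yl]-3-[(triethylsilyl)oxy]-7-(trimethylsilyl)hept-5-enethioate | CC(=O)/C=C/[C@@H](C(=O)SCC)[C@@H](O[Si](CC)(CC)CC)C/C=C(\C[Si](C)(C)C)C=O
F5 | step 13 | S-ethyl (2R,3S,5Z,7E)-2-[(1E)-3-oxobut-1-en-1-yl]-8-(4,4,5,5-tetramethyl-1,3,2-dioxaborolan-2-yl)-3-[(triethylsilyl)oxy]-6-[(trimethylsilyl)methyl]octa-5,7-dienethioate | CC(=O)/C=C/[C@@H](C(=O)SCC)[C@@H](O[Si](CC)(CC)CC)C/C=C(\C[Si](C)(C)C)/C=C/B1OC(C)(C)C(C)(C)O1
F6 | step 13 | S-ethyl (2R,3S,5Z,7E)-8-(acetyloxy)-2-[(1E)-3-oxobut-1-en-1-yl]-3-[(triethylsilyl)oxy]-6-[(trimethylsilyl)methyl]octa-5,7-dienethioate | CC(=O)/C=C/[C@@H](C(=O)SCC)[C@@H](O[Si](CC)(CC)CC)C/C=C(\C[Si](C)(C)C)/C=C/OC(C)=O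
F7 | step 13 | S-ethyl 7-acetyl-6-(acetyloxy)-2-[(triethylsilyl)oxy]-4-[(trimethylsilyl)methyl]-2,3,3a,6,7,7a-hexahydro-1H-indene-1-carbothioate (configuration as in 23) | C[Si](C)(C)CC1=C[C@@H](OC(C)=O)[C@@H](C(C)=O)[C@@H]2[C@@H](C(=O)SCC)[C@@H](O[Si](CC)(CC)CC)C[C@@H]12
F8 | step 13 | S-ethyl 6-(acetyloxy)-7-(prop-1-en-2-yl)-2-[(triethylsilyl)oxy]-4-[(trimethylsilyl)methyl]-2,3,3a,6,7,7a-hexahydro-1H-indene-1-carbothioate (configuration as in 23) | C[Si](C)(C)CC1=C[C@@H](OC(C)=O)[C@@H](C(C)=C)[C@@H]2[C@@H](C(=O)SCC)[C@@H](O[Si](CC)(CC)CC)C[C@@H]12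
F9 | step 12 | S-ethyl 7-(propan-2-yl)-6-(4,4,5,5-tetramethyl-1,3,2-dioxaborolan-2-yl)-2-[(triethylsilyl)oxy]-4-[(trimethylsilyl)methyl]-2,3,3a,6,7,7a-hexahydro-1H-indene-1-carbothioate (configuration as in 23) | C[Si](C)(C)CC1=C[C@@H](B3OC(C)(C)C(C)(C)O3)[C@@H](C(C)C)[C@@H]2[C@@H](C(=O)SCC)[C@@H](O[Si](CC)(CC)CC)C[C@@H]12
F10 | step 12 | S-ethyl 6-hydroxy-7-(propan-2-yl)-2-[(triethylsilyl)oxy]-4-[(trimethylsilyl)methyl]-2,3,3a,6,7,7a-hexahydro-1H-indene-1-carbothioate (configuration as in 23) | C[Si](C)(C)CC1=C[C@@H](O)[C@@H](C(C)C)[C@@H]2[C@@H](C(=O)SCC)[C@@H](O[Si](CC)(CC)CC)C[C@@H]12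
F11 | step 15 | S-ethyl (1R,2S,3aR,6R,7S,7aR)-6-(acetyloxy)-2-({2-[bis(2,2,2-trifluoroethoxy)phosphoryl]propanoyl}oxy)-4-methylidene-7-(propan-2-yl)octahydro-1H-indene-1-carbothioate | C=C1C[C@@H](OC(C)=O)[C@@H](C(C)C)[C@@H]2[C@@H](C(=O)SCC)[C@@H](OC(=O)C(C)P(=O)(OCC(F)(F)F)OCC(F)(F)F)C[C@@H]12
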